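**Strategy.** The carbocycle of the coumarin (C4a–C5–C6–C7–C8–C8a) carries oxygen at C7 and C8a, methyl at C6 and C8, and carbon at C4a and C5, which is the substitution pattern of a C-methylated polyketide. The ring is therefore cut at C4a–C5 and unfolded into a linear diketo-dioxinone that already holds both methyl groups and the silylated (1''R,2''S) side chain. One base/acid operation closes the benzene ring by intramolecular aldol condensation and should deliver the hexasubstituted, acetonide-masked resorcylate with all six substituents in place. Reduction to the salicylaldehyde and Knoevenagel lactonisation with a dihydropyranone acetate then complete the coumarin.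

Key step: step 7

Remark: ring positions are given in coumarin numbering throughout (C1'' benzylic carbon and C2'' carbinol carbon of the C5 side chain; C2'–C6' for the dihydropyranone). Compounds 8, 9 and 10 are mixtures of epimers at the future C6 and C8, which is of no consequence because both carbons become aromatic.

Step 1
Reactants: 1 methyl (S)-3-hydroxybutanoate
Product: 2 methyl (2S,3S)-3-hydroxy-2-methylbutanoate
Conditions: LiN(i-Pr)2 (2.2 equiv), THF, −78 to −20 °C; MeI, DMPU, −78 to 0 °C; aq. NH4Cl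
Reagents that add atoms: iodomethane, CI
Why: Fráter–Seebach alkylation, in which the dilithiated alkoxide–enolate is held in a six-membered chelate and iodomethane should enter on the face away from the C3 methyl group, setting C2 anti to the untouched (S)-carbinol centre.

Step 2
Reactants: 2 methyl (2S,3S)-3-hydroxy-2-methylbutanoate
Product: 3 methyl (2S,3S)-3-[(tert-butyldimethylsilyl)oxy]-2-methylbutanoate
Conditions: TBSCl, imidazole, DMF, rt
Reagents that add atoms: tert-butyldimethylsilyl chloride, CC(C)(C)[Si](C)(C)Cl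
Why: Imidazole-promoted silyl ether formation on the only hydroxyl group, under conditions too mild to enolise the ester, so both stereocentres are carried through.

Step 3
Reactants: 3 methyl (2S,3S)-3-[(tert-butyldimethylsilyl)oxy]-2-methylbutanoate
Product: 4 (2S,3S)-3-[(tert-butyldimethylsilyl)oxy]-N-methoxy-N,2-dimethylbutanamide
Conditions: MeNH(OMe)·HCl, i-PrMgCl, THF, −20 to 0 °C; aq. NH4Cl
Reagents that add atoms: N,O-dimethylhydroxylamine hydrochloride, CNOC.Cl
Why: Weinreb amide formation by aminolysis of the methyl ester with the chloromagnesium amide made in the flask, a low-temperature procedure that is routinely used on α-methyl-β-silyloxy esters without epimerisation.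

Step 4
Reactants: 5 2,2,6-trimethyl-4H-1,3-dioxin-4-one
Product: 6 6-ethyl-2,2-dimethyl-4H-1,3-dioxin-4-one
Conditions: LiN(i-Pr)2, THF, −78 °C; MeI, DMPU, −78 to −40 °C; aq. NH4Cl
Reagents that add atoms: iodomethane, CI
Why: Vinylogous (γ) alkylation of the lithium dienolate of the dioxinone, which in the presence of a polar cosolvent should take up the methyl group at the exocyclic carbon.

Step 5
Reactants: 6 6-ethyl-2,2-dimethyl-4H-1,3-dioxin-4-one; 7 propionyl chloride
Product: 8 2,2-dimethyl-6-(3-oxopentan-2-yl)-4H-1,3-dioxin-4-one (racemic)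
Conditions: 6 (2 equiv), LiN(SiMe3)2 (2 equiv), THF, −78 °C; 7 (1 equiv), −78 °C; aq. NH4Cl
Reagents that add atoms: none
Why: Vinylogous C-acylation of a dioxinone lithium dienolate with an acid chloride, in which the second equivalent of dienolate deprotonates the more acidic keto-dioxinone as it forms and so prevents a second acylation.

Step 6
Reactants: 8 2,2-dimethyl-6-(3-oxopentan-2-yl)-4H-1,3-dioxin-4-one; 4 (2S,3S)-3-[(tert-butyldimethylsilyl)oxy]-N-methoxy-N,2-dimethylbutanamide
Product: 9 6-[(6S,7S)-7-[(tert-butyldimethylsilyl)oxy]-4,6-dimethyl-3,5-dioxooctan-2-yl]-2,2-dimethyl-4H-1,3-dioxin-4-one (mixture of epimers at C2 and C4 of the chain)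
Conditions: 8 (1.3 equiv), LiN(i-Pr)2 (2.1 equiv per 8), THF, −78 to −40 °C; 4, −78 to −20 °C; aq. NH4Cl
Reagents that add atoms: none
Why: Claisen-type C-acylation of a 1,3-dicarbonyl dianion with a Weinreb amide, in which the second deprotonation takes place at the ethyl-ketone CH2, this most basic carbon attacks the amide, and the chelated tetrahedral adduct protects the product until quench while the α-centre of 4 is too weakly acidic to be enolised by the dianion.

Step 7
Reactants: 9 6-[(6S,7S)-7-[(tert-butyldimethylsilyl)oxy]-4,6-dimethyl-3,5-dioxooctan-2-yl]-2,2-dimethyl-4H-1,3-dioxin-4-one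
Product: 11 5-[(2R,3S)-3-[(tert-butyldimethylsilyl)oxy]butan-2-yl]-7-hydroxy-2,2,6,8-tetramethyl-4H-1,3-benzodioxin-4-one, via aldol adduct 10 (not isolated)
Conditions: Et3N (3 equiv), CH2Cl2, 0 °C to rt; then CF3CO2H (5 equiv), 0 °C, 30 min
Reagents that add atoms: none
Why: Triethylamine enolises the tricarbonyl array reversibly, and the vinylogous dienolate formed by loss of the C8 proton attacks the C5 ketone through the dioxinone α-carbon (future C4a) to give aldol adduct 10, from which acid removes water across C4a–C5 before the C7 ketone tautomerises to the phenol. The closest known reaction type is the biomimetic aldol aromatisation of diketo-dioxinones to acetonide-masked resorcylates. The single new ring, the carbocycle C4a–C5–C6–C7–C8–C8a, closes in a 6-(enolexo)-exo-trig mode by formation of the C4a–C5 bond. No stereocentre is created, because the three transient sp3 centres of 10 disappear on aromatisation, and C1'' and C2'' are carried through unchanged. The step needs C-attack of C4a at C5 in preference to lactone- or pyranone-forming O-cyclisations, and this is secured by the dioxinone, which ties the carboxyl terminus and the C8a oxygen into one ring so that only the aldol mode leads to a stable product. Retention at C1'' is secured because the protons at C6 and C8, each flanked by two carbonyl-type groups, are removed far more readily than the C1'' proton, so the amine should neither enolise towards the side chain nor trigger loss of the silyloxy group.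

Step 8
Reactants: 11 5-[(2R,3S)-3-[(tert-butyldimethylsilyl)oxy]butan-2-yl]-7-hydroxy-2,2,6,8-tetramethyl-4H-1,3-benzodioxin-4-one
Product: 12 7-[(tert-butyldimethylsilyl)oxy]-5-[(2R,3S)-3-[(tert-butyldimethylsilyl)oxy]butan-2-yl]-2,2,6,8-tetramethyl-4H-1,3-benzodioxin-4-one
Conditions: TBSOTf, 2,6-lutidine, CH2Cl2, 0 °C
Reagents that add atoms: tert-butyldimethylsilyl trifluoromethanesulfonate, CC(C)(C)[Si](C)(C)OS(=O)(=O)C(F)(F)F
Why: Silyl ether formation on a di-ortho-substituted phenol with the reactive silyl triflate, which removes the acidic OH that would otherwise sit para to the carbonyl as a phenoxide and slow the hydride reduction.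

Step 9
Reactants: 12 7-[(tert-butyldimethylsilyl)oxy]-5-[(2R,3S)-3-[(tert-butyldimethylsilyl)oxy]butan-2-yl]-2,2,6,8-tetramethyl-4H-1,3-benzodioxin-4-one
Product: 14 4-[(tert-butyldimethylsilyl)oxy]-6-[(2R,3S)-3-[(tert-butyldimethylsilyl)oxy]butan-2-yl]-2-hydroxy-3,5-dimethylbenzaldehyde, via lactol 13 (not isolated)
Conditions: i-Bu2AlH (1.3 equiv), CH2Cl2, −78 °C; aq. potassium sodium tartrate (KNaC4H4O6), rt
Reagents that add atoms: none
Why: Partial hydride reduction of a 2,2-dimethyl-1,3-benzodioxin-4-one, in which the cyclic aluminium hemiacetal should persist at −78 °C and collapse only on work-up with loss of acetone to the salicylaldehyde.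

Step 10
Reactants: 15 methyl (R)-3-hydroxybutanoate
Product: 16 methyl (R)-3-[(tert-butyldimethylsilyl)oxy]butanoate
Conditions: TBSCl, imidazole, DMF, rt
Reagents that add atoms: tert-butyldimethylsilyl chloride, CC(C)(C)[Si](C)(C)Cl
Why: Imidazole-promoted silyl ether formation, which masks the hydroxyl group before the strongly basic Claisen step and leaves the (R) centre untouched.

Step 11
Reactants: 16 methyl (R)-3-[(tert-butyldimethylsilyl)oxy]butanoate; 17 methyl acetoacetate
Product: 18 methyl (7R)-7-[(tert-butyldimethylsilyl)oxy]-3,5-dioxooctanoate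
Conditions: 17 (2.2 equiv), NaH, THF, 0 °C; n-BuLi, 0 °C; 16, 0 °C to rt; aq. HCl
Reagents that add atoms: none
Why: Huckin–Weiler Claisen condensation, in which the β-keto ester dianion attacks the ester carbonyl of 16 through its terminal carbon and the excess dianion takes up the acidic proton of the 3,5-dioxo ester.

Step 12
Reactants: 18 methyl (7R)-7-[(tert-butyldimethylsilyl)oxy]-3,5-dioxooctanoate
Product: 20 methyl 2-[(2R)-2-methyl-4-oxo-3,4-dihydro-2H-pyran-6-yl]acetate, via hydroxy diketone 19 (not isolated)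
Conditions: aq. HF (48%), MeCN, 0 °C to rt; then TsOH·H2O (cat.), CH2Cl2, rt
Reagents that add atoms: none
Why: Desilylation followed by acid-catalysed cyclodehydration of a δ-hydroxy-β-diketone, in which the C7 hydroxyl adds to the C3 ketone (the only six-membered hemiketal available) and loss of water gives the vinylogous ester without touching the carbinol C–O bond or the (R) centre.

Step 13
Reactants: 14 4-[(tert-butyldimethylsilyl)oxy]-6-[(2R,3S)-3-[(tert-butyldimethylsilyl)oxy]butan-2-yl]-2-hydroxy-3,5-dimethylbenzaldehyde; 20 methyl 2-[(2R)-2-methyl-4-oxo-3,4-dihydro-2H-pyran-6-yl]acetate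
Product: 22 7-[(tert-butyldimethylsilyl)oxy]-5-[(2R,3S)-3-[(tert-butyldimethylsilyl)oxy]butan-2-yl]-6,8-dimethyl-3-[(2R)-2-methyl-4-oxo-3,4-dihydro-2H-pyran-6-yl]-2H-chromen-2-one, via arylidene ester 21 (not isolated)
Conditions: piperidine (0.2 equiv), AcOH (0.2 equiv), 4 Å molecular sieves, toluene, 80 °C
Reagents that add atoms: none
Why: Knoevenagel condensation followed by lactonisation (Knoevenagel coumarin synthesis), in which the methylene flanked by the ester and the vinylogous-ester carbon is the only doubly activated position of 20 and attack of the phenol on the methyl ester should make the sequence irreversible.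

Step 14
Reactants: 22 7-[(tert-butyldimethylsilyl)oxy]-5-[(2R,3S)-3-[(tert-butyldimethylsilyl)oxy]butan-2-yl]-6,8-dimethyl-3-[(2R)-2-methyl-4-oxo-3,4-dihydro-2H-pyran-6-yl]-2H-chromen-2-one
Product: 23 7-hydroxy-5-[(2R,3S)-3-hydroxybutan-2-yl]-6,8-dimethyl-3-[(2R)-2-methyl-4-oxo-3,4-dihydro-2H-pyran-6-yl]-2H-chromen-2-one (CNP0291478.1)
Conditions: HF·pyridine, pyridine, THF, 0 °C to rt
Reagents that add atoms: none
Why: Fluoride-mediated cleavage of the aryl and the secondary alkyl silyl ether under buffered, non-basic conditions, which should avoid retro-oxa-Michael opening of the dihydropyranone and touches no stereocentre.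

**Compound list**

1 | methyl (S)-3-hydroxybutanoate | C[C@H](O)CC(=O)OC | starting material
2 | methyl (2S,3S)-3-hydroxy-2-methylbutanoate | COC(=O)[C@@H](C)[C@H](C)O | intermediate
3 | methyl (2S,3S)-3-[(tert-butyldimethylsilyl)oxy]-2-methylbutanoate | COC(=O)[C@@H](C)[C@H](C)O[Si](C)(C)C(C)(C)C | intermediate
4 | (2S,3S)-3-[(tert-butyldimethylsilyl)oxy]-N-methoxy-N,2-dimethylbutanamide | CON(C)C(=O)[C@@H](C)[C@H](C)O[Si](C)(C)C(C)(C)C | intermediate
5 | 2,2,6-trimethyl-4H-1,3-dioxin-4-one | CC1=CC(=O)OC(C)(C)O1 | starting material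
6 | 6-ethyl-2,2-dimethyl-4H-1,3-dioxin-4-one | CCC1=CC(=O)OC(C)(C)O1 | intermediate
7 | propionyl chloride | CCC(=O)Cl | starting material
8 | 2,2-dimethyl-6-(3-oxopentan-2-yl)-4H-1,3-dioxin-4-one (racemic) | CCC(=O)C(C)C1=CC(=O)OC(C)(C)O1 | intermediate
9 | 6-[(6S,7S)-7-[(tert-butyldimethylsilyl)oxy]-4,6-dimethyl-3,5-dioxooctan-2-yl]-2,2-dimethyl-4H-1,3-dioxin-4-one (epimers at chain C2 and C4) | CC1(C)OC(=O)C=C(O1)C(C)C(=O)C(C)C(=O)[C@@H](C)[C@H](C)O[Si](C)(C)C(C)(C)C | intermediate
10 | aldol adduct, not isolated: 5-[(2S,3S)-3-[(tert-butyldimethylsilyl)oxy]butan-2-yl]-5-hydroxy-2,2,6,8-tetramethyl-4a,5-dihydro-4H-1,3-benzodioxine-4,7(6H)-dione (diastereomers at C4a, C5, C6) | CC1(C)OC(=O)C2C(O1)=C(C)C(=O)C(C)C2(O)[C@@H](C)[C@H](C)O[Si](C)(C)C(C)(C)C | intermediate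
11 | 5-[(2R,3S)-3-[(tert-butyldimethylsilyl)oxy]butan-2-yl]-7-hydroxy-2,2,6,8-tetramethyl-4H-1,3-benzodioxin-4-one | CC1(C)OC(=O)c2c(O1)c(C)c(O)c(C)c2[C@@H](C)[C@H](C)O[Si](C)(C)C(C)(C)C | intermediate
12 | 7-[(tert-butyldimethylsilyl)oxy]-5-[(2R,3S)-3-[(tert-butyldimethylsilyl)oxy]butan-2-yl]-2,2,6,8-tetramethyl-4H-1,3-benzodioxin-4-one | CC1(C)OC(=O)c2c(O1)c(C)c(O[Si](C)(C)C(C)(C)C)c(C)c2[C@@H](C)[C@H](C)O[Si](C)(C)C(C)(C)C | intermediate
13 | lactol, not isolated: 7-[(tert-butyldimethylsilyl)oxy]-5-[(2R,3S)-3-[(tert-butyldimethylsilyl)oxy]butan-2-yl]-2,2,6,8-tetramethyl-4H-1,3-benzodioxin-4-ol | CC1(C)OC(O)c2c(O1)c(C)c(O[Si](C)(C)C(C)(C)C)c(C)c2[C@@H](C)[C@H](C)O[Si](C)(C)C(C)(C)C | intermediate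
14 | 4-[(tert-butyldimethylsilyl)oxy]-6-[(2R,3S)-3-[(tert-butyldimethylsilyl)oxy]butan-2-yl]-2-hydroxy-3,5-dimethylbenzaldehyde | O=Cc1c(O)c(C)c(O[Si](C)(C)C(C)(C)C)c(C)c1[C@@H](C)[C@H](C)O[Si](C)(C)C(C)(C)C | intermediate
15 | methyl (R)-3-hydroxybutanoate | C[C@@H](O)CC(=O)OC | starting material
16 | methyl (R)-3-[(tert-butyldimethylsilyl)oxy]butanoate | C[C@@H](O[Si](C)(C)C(C)(C)C)CC(=O)OC | intermediate
17 | methyl acetoacetate | CC(=O)CC(=O)OC | starting material
18 | methyl (7R)-7-[(tert-butyldimethylsilyl)oxy]-3,5-dioxooctanoate | COC(=O)CC(=O)CC(=O)C[C@@H](C)O[Si](C)(C)C(C)(C)C | intermediate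
19 | hydroxy diketone, not isolated: methyl (7R)-7-hydroxy-3,5-dioxooctanoate | COC(=O)CC(=O)CC(=O)C[C@@H](C)O | intermediate
20 | methyl 2-[(2R)-2-methyl-4-oxo-3,4-dihydro-2H-pyran-6-yl]acetate | COC(=O)CC1=CC(=O)C[C@@H](C)O1 | intermediate
21 | arylidene ester, not isolated: methyl 3-{4-[(tert-butyldimethylsilyl)oxy]-6-[(2R,3S)-3-[(tert-butyldimethylsilyl)oxy]butan-2-yl]-2-hydroxy-3,5-dimethylphenyl}-2-[(2R)-2-methyl-4-oxo-3,4-dihydro-2H-pyran-6-yl]prop-2-enoate (alkene geometry not fixed) | COC(=O)C(=Cc1c(O)c(C)c(O[Si](C)(C)C(C)(C)C)c(C)c1[C@@H](C)[C@H](C)O[Si](C)(C)C(C)(C)C)C2=CC(=O)C[C@@H](C)O2 | intermediate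
22 | 7-[(tert-butyldimethylsilyl)oxy]-5-[(2R,3S)-3-[(tert-butyldimethylsilyl)oxy]butan-2-yl]-6,8-dimethyl-3-[(2R)-2-methyl-4-oxo-3,4-dihydro-2H-pyran-6-yl]-2H-chromen-2-one | Cc1c(O[Si](C)(C)C(C)(C)C)c(C)c2oc(=O)c(C3=CC(=O)C[C@@H](C)O3)cc2c1[C@@H](C)[C@H](C)O[Si](C)(C)C(C)(C)C | intermediate
23 | 7-hydroxy-5-[(2R,3S)-3-hydroxybutan-2-yl]-6,8-dimethyl-3-[(2R)-2-methyl-4-oxo-3,4-dihydro-2H-pyran-6-yl]-2H-chromen-2-one (CNP0291478.1) | Cc1c(O)c(C)c2oc(=O)c(C3=CC(=O)C[C@@H](C)O3)cc2c1[C@@H](C)[C@H](C)O | target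

**Step count.** Total: 14 steps. Longest linear sequence: 9 steps (steps 1, 2, 3, 6, 7, 8, 9, 13 and 14, from methyl (S)-3-hydroxybutanoate).

**Steps most likely to fail**

Step 7. The C5 carbonyl is branched on both sides, so carbon–carbon bond formation may be slow. O-cyclisation to a pyranone, β-elimination of the silyloxy group, or acid-induced desilylation followed by lactonisation onto the dioxinone carbonyl could then overtake the aldol closure. The fallback takes the two C-methyl groups out of the folding step and installs them on the finished arene; it sets out from 5 and 4 and comes back at 12, at the cost of one extra step. Compound 5 is γ-acetylated (LiN(SiMe3)2, acetyl chloride, THF, −78 °C) to 2,2-dimethyl-6-(2-oxopropyl)-4H-1,3-dioxin-4-one F1. Its dianion (LiN(i-Pr)2, THF, −78 °C) is acylated by 4 to 6-[(5S,6S)-6-[(tert-butyldimethylsilyl)oxy]-5-methyl-2,4-dioxoheptyl]-2,2-dimethyl-4H-1,3-dioxin-4-one F2. This unbranched chain should aromatise under the standard conditions (Et3N, CH2Cl2; then CF3CO2H) to 5-[(2R,3S)-3-[(tert-butyldimethylsilyl)oxy]butan-2-yl]-7-hydroxy-2,2-dimethyl-4H-1,3-benzodioxin-4-one F3. Electrophilic bromination of the two free positions ortho to the phenol (N-bromosuccinimide, 2.1 equiv, MeCN, 0 °C) gives the 6,8-dibromo-7-hydroxy benzodioxinone F4, and silylation (TBSOTf, 2,6-lutidine) gives the 6,8-dibromo-7-silyloxy benzodioxinone F5. A double Suzuki–Miyaura methylation (trimethylboroxine, Pd(OAc)2, 2-dicyclohexylphosphino-2',6'-dimethoxybiphenyl, K3PO4, toluene, 100 °C) then delivers 12.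

Step 6. A secondary carbon nucleophile must attack an α-branched amide, so the addition may be slow, and proton transfer between the dianion and the amide on warming would stall the reaction and endanger the α-centre. The fallback replaces the acylation by an aldol addition and an oxidation; it sets out from 4 and 8 and comes back at 9, at the cost of two extra steps. Amide 4 is reduced (i-Bu2AlH, THF, −78 °C) to (2S,3S)-3-[(tert-butyldimethylsilyl)oxy]-2-methylbutanal F6. The dianion of 8 (LiN(i-Pr)2, THF, −78 °C) should add to F6 rapidly to give the β-hydroxy ketone 6-[7-[(tert-butyldimethylsilyl)oxy]-5-hydroxy-4,6-dimethyl-3-oxooctan-2-yl]-2,2-dimethyl-4H-1,3-dioxin-4-one F7, with the two side-chain centres configured as in 4 and the others as a mixture. Oxidation with Dess–Martin periodinane (NaHCO3, CH2Cl2) gives 9.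

Step 13. The amine catalyst may attack the vinylogous ester and open the dihydropyranone, iminium formation at the di-ortho-substituted aldehyde may be slow, and the dienolate of 20 may condense through its ring carbon instead of the exocyclic methylene. The fallback builds the coumarin first and the dihydropyranone last; it sets out from 14 and 16 and comes back at 23, replacing steps 11 to 14. Compound 14 is condensed with Meldrum's acid (2,2-dimethyl-1,3-dioxane-4,6-dione, piperidinium acetate, EtOH) to 7-[(tert-butyldimethylsilyl)oxy]-5-[(2R,3S)-3-[(tert-butyldimethylsilyl)oxy]butan-2-yl]-6,8-dimethyl-2-oxo-2H-chromene-3-carboxylic acid F8. This is activated (1H-benzotriazole, SOCl2, CH2Cl2) as the N-acylbenzotriazole of that acid F9. In parallel, 16 is converted (MeNH(OMe)·HCl, i-PrMgCl) into (3R)-3-[(tert-butyldimethylsilyl)oxy]-N-methoxy-N-methylbutanamide F10 and then (MeMgBr, THF, 0 °C) into (4R)-4-[(tert-butyldimethylsilyl)oxy]pentan-2-one F11. The kinetic lithium enolate of F11 (LiN(SiMe3)2, THF, −78 °C, two equivalents) is C-acylated by F9 to the tris-silylated 1-(coumarin-3-yl)hexane-1,3-dione F12. Aqueous HF in MeCN should then remove all three silyl groups and close the dihydropyranone by cyclodehydration of the δ-hydroxy-1,3-diketone, giving 23 directly.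

**Further compounds**

F1 | step 7 | 2,2-dimethyl-6-(2-oxopropyl)-4H-1,3-dioxin-4-one | CC(=O)CC1=CC(=O)OC(C)(C)O1
F2 | step 7 | 6-[(5S,6S)-6-[(tert-butyldimethylsilyl)oxy]-5-methyl-2,4-dioxoheptyl]-2,2-dimethyl-4H-1,3-dioxin-4-one | CC1(C)OC(=O)C=C(O1)CC(=O)CC(=O)[C@@H](C)[C@H](C)O[Si](C)(C)C(C)(C)C
F3 | step 7 | 5-[(2R,3S)-3-[(tert-butyldimethylsilyl)oxy]butan-2-yl]-7-hydroxy-2,2-dimethyl-4H-1,3-benzodioxin-4-one | CC1(C)OC(=O)c2c(O1)cc(O)cc2[C@@H](C)[C@H](C)O[Si](C)(C)C(C)(C)C
F4 | step 7 | 6,8-dibromo-5-[(2R,3S)-3-[(tert-butyldimethylsilyl)oxy]butan-2-yl]-7-hydroxy-2,2-dimethyl-4H-1,3-benzodioxin-4-one | CC1(C)OC(=O)c2c(O1)c(Br)c(O)c(Br)c2[C@@H](C)[C@H](C)O[Si](C)(C)C(C)(C)C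
F5 | step 7 | 6,8-dibromo-7-[(tert-butyldimethylsilyl)oxy]-5-[(2R,3S)-3-[(tert-butyldimethylsilyl)oxy]butan-2-yl]-2,2-dimethyl-4H-1,3-benzodioxin-4-one | CC1(C)OC(=O)c2c(O1)c(Br)c(O[Si](C)(C)C(C)(C)C)c(Br)c2[C@@H](C)[C@H](C)O[Si](C)(C)C(C)(C)C
F6 | step 6 | (2S,3S)-3-[(tert-butyldimethylsilyl)oxy]-2-methylbutanal | O=C[C@@H](C)[C@H](C)O[Si](C)(C)C(C)(C)C
F7 | step 6 | 6-[7-[(tert-butyldimethylsilyl)oxy]-5-hydroxy-4,6-dimethyl-3-oxooctan-2-yl]-2,2-dimethyl-4H-1,3-dioxin-4-one (side-chain centres as in 4) | CC1(C)OC(=O)C=C(O1)C(C)C(=O)C(C)C(O)[C@@H](C)[C@H](C)O[Si](C)(C)C(C)(C)C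
F8 | step 13 | 7-[(tert-butyldimethylsilyl)oxy]-5-[(2R,3S)-3-[(tert-butyldimethylsilyl)oxy]butan-2-yl]-6,8-dimethyl-2-oxo-2H-chromene-3-carboxylic acid | Cc1c(O[Si](C)(C)C(C)(C)C)c(C)c2oc(=O)c(C(=O)O)cc2c1[C@@H](C)[C@H](C)O[Si](C)(C)C(C)(C)C
F9 | step 13 | 3-(1H-benzotriazol-1-ylcarbonyl)-7-[(tert-butyldimethylsilyl)oxy]-5-[(2R,3S)-3-[(tert-butyldimethylsilyl)oxy]butan-2-yl]-6,8-dimethyl-2H-chromen-2-one | Cc1c(O[Si](C)(C)C(C)(C)C)c(C)c2oc(=O)c(C(=O)n3nnc4ccccc34)cc2c1[C@@H](C)[C@H](C)O[Si](C)(C)C(C)(C)C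
F10 | step 13 | (3R)-3-[(tert-butyldimethylsilyl)oxy]-N-methoxy-N-methylbutanamide | CON(C)C(=O)C[C@@H](C)O[Si](C)(C)C(C)(C)C
F11 | step 13 | (4R)-4-[(tert-butyldimethylsilyl)oxy]pentan-2-one | CC(=O)C[C@@H](C)O[Si](C)(C)C(C)(C)C
F12 | step 13 | (5R)-5-[(tert-butyldimethylsilyl)oxy]-1-{7-[(tert-butyldimethylsilyl)oxy]-5-[(2R,3S)-3-[(tert-butyldimethylsilyl)oxy]butan-2-yl]-6,8-dimethyl-2-oxo-2H-chromen-3-yl}hexane-1,3-dione | Cc1c(O[Si](C)(C)C(C)(C)C)c(C)c2oc(=O)c(C(=O)CC(=O)C[C@@H](C)O[Si](C)(C)C(C)(C)C)cc2c1[C@@H](C)[C@H](C)O[Si](C)(C)C(C)(C)C
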